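Do not carry a plateau percentage from one flask to the next: the dusk run stays near 50.2% and the dawn run near 68.5%, each flat within its scatter.

| setting | dusk | dawn | flask |
|---|---|---|---|
| J | 0.76 M | 1.2 M | 0.54 M |
| remark | run made earlier | run made earlier |  |
| time |  |  | 12 h |

- dusk (time / h: E / %): 2.00: 50; 4.00: 51; 6.00: 50; 8.00: 48; 10.0: 53; 12.0: 49
- dawn (time / h: E / %): 0.833: 68; 2.50: 69; 4.00: 70; 6.00: 69; 10.0: 67; 12.0: 68

(readings scatter by 1.5 percentage points)

- percentages count the J that a species holds: one E counts as two
- a reading or a percentage of E counts all its forms, free or not
- the reaction counts as stopped when no species that holds the J changes by six tenths of a point or more over the second half of the time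

- the state of affairs at 12 h: stopped, and by what, or still going (it is still moving / all of J has reacted / forward and back rates have come level)
- E at 12 h, in percent of the J charged

Multiply each charge by the fraction not counted in E: dusk leaves 0.379 M and dawn leaves 0.378 M. Carry this reading, the remainder, the concentration of charged J held outside E.

Now solve two extreme flasks. In the first, E stays dissolved, so the constant read from dusk, E over the remainder squared, 1.33 M⁻¹, holds; that version of the flask then gives 44.4%. But dawn reads 2.88 M⁻¹, a larger value, so this version fails on the runs. In the second, E beyond a dissolved limit leaves solution and the remainder stays put, which gives 30.0%. The two runs read the same remainder and put no figure on the limit, so I expect the flask between these two, within the scatter of the readings, and I commit to the lower one. Dawn read flat by 0.833 h, so I expect 12 h to be ample.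

The forecast says 30% and forward and back rates have come level: “Constant free J instead suggests E saturating or separating as a second phase”.

The flask gives 29.8%, and forward and back rates have come level.

    L ⇌ E, rate k1*(cs1 - [E]) while solid is left; crystals form when [E] > cs1 (solubility = 39.0 mM, k = 0.105 s⁻¹)
    J ⇌ G (K = 0.833, k = 0.00669 s⁻¹)
    2 J ⇌ E (K = 0.911 M⁻¹, k = 0.0189 M⁻¹ s⁻¹)

In this flask J at 38.3% and G at 31.9% of the charge stand outside E, together 0.379 M, where the reckoning carried 0.378 M. The way back, E to 2 J, is the main reason E stops short in this flask: without it, E at the asked time stands at 99.6% against 29.8%. For a further flask charged with 2.2 M of J, the remainder gives 82.8%, and that flask holds 82.8%.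

The earlier runs and the new flask are simulated for substances that don't exist, and the scatter is random.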